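**Plan**
- Retrosynthesis cuts the pyran ring last, at C3=C4 and O1–C2 of the chromene, to give a 2,6-dihydroxybenzaldehyde that already carries the side chain, plus a 2-methylprop-1-enyl boron reagent. It then cuts the aryl–ketone bond (aryllithium plus an (S)-3-silyloxy-3-phenylpropanoyl Weinreb amide) and the aryl–CHO bond.
- Forward: the bis-MOM ether of 5-methoxyresorcinol is formylated between its two OMOM groups. The aldehyde, masked in the flask as an α-amino alkoxide, is lithiated at one of its two equivalent ring CH positions and acylated. Acid removes all protecting groups, and the pyran ring is closed in the last step.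
- Enabling feature: the formyl carbon (future C4) sits on the benzene ring between two phenolic oxygens. The one ortho to the ketone (future 5-OH) is held in a six-membered hydrogen-bonded chelate with the C6 ketone carbonyl, which leaves the oxygen para to the ketone (future O1) to close the pyran ring.
- Stereochemistry: the single (S) carbinol centre is bought with ethyl (S)-3-hydroxy-3-phenylpropanoate and no step breaks a bond to it.

Key step: step 7

Assumption: the three starting materials are taken as purchasable, the hydroxy ester as the single (S) enantiomer; chromene numbering (O1, C2, C3, C4, C4a, C5 to C8, C8a) is used for the target.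

Step 1
Reactants: 1 5-methoxyresorcinol (5-methoxybenzene-1,3-diol)
Product: 2 1-methoxy-3,5-bis(methoxymethoxy)benzene
Conditions: NaH, MOMCl, DMF, 0 °C to rt
Reagents that add atoms: chloromethyl methyl ether (MOMCl), COCCl
Why: Double Williamson etherification of the two phenoxides should be clean because 1 has no other reactive site, and it installs the acetal ethers that direct both later lithiations.

Step 2
Reactants: 2 1-methoxy-3,5-bis(methoxymethoxy)benzene
Product: 4 4-methoxy-2,6-bis(methoxymethoxy)benzaldehyde, via aryllithium 3 (not isolated)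
Conditions: n-BuLi, TMEDA, THF, 0 °C; DMF, 0 °C to rt; aq NH4Cl
Reagents that add atoms: N,N-dimethylformamide (DMF), CN(C)C=O
Why: Directed ortho-metalation should occur at the ring CH between the two OMOM groups, where two acetal oxygens hold lithium, and DMF formylates aryllithium 3 (Bouveault aldehyde synthesis); the product keeps a mirror plane, so its two remaining ring CH positions are equivalent.

Step 3
Reactants: 5 ethyl (S)-3-hydroxy-3-phenylpropanoate
Product: 6 ethyl (S)-3-{[tert-butyl(dimethyl)silyl]oxy}-3-phenylpropanoate
Conditions: TBSCl, imidazole, DMF, rt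
Reagents that add atoms: tert-butyldimethylsilyl chloride (TBSCl), CC(C)(C)[Si](C)(C)Cl
Why: Imidazole-promoted O-silylation of the secondary alcohol does not break the C–O bond of the stereocentre, so the (S) configuration of 5 should be retained.

Step 4
Reactants: 6 ethyl (S)-3-{[tert-butyl(dimethyl)silyl]oxy}-3-phenylpropanoate
Product: 7 (S)-3-{[tert-butyl(dimethyl)silyl]oxy}-N-methoxy-N-methyl-3-phenylpropanamide
Conditions: MeNHOMe·HCl, i-PrMgCl, THF, −20 to 0 °C
Reagents that add atoms: N,O-dimethylhydroxylamine hydrochloride, CNOC.Cl
Why: Aminolysis of the ester by the chloromagnesium amide of N,O-dimethylhydroxylamine (Weinreb amide formation) should be faster below 0 °C than enolisation and loss of the β-silyloxy group, and it leaves the stereocentre untouched.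

Step 5
Reactants: 4 4-methoxy-2,6-bis(methoxymethoxy)benzaldehyde; 7 (S)-3-{[tert-butyl(dimethyl)silyl]oxy}-N-methoxy-N-methyl-3-phenylpropanamide
Product: 10 3-[(3S)-3-{[tert-butyl(dimethyl)silyl]oxy}-3-phenylpropanoyl]-4-methoxy-2,6-bis(methoxymethoxy)benzaldehyde, via lithium amino alkoxide 8 (not isolated), via aryllithium 9 (not isolated)
Conditions: 1-methylpiperazine, n-BuLi, THF, −20 °C; n-BuLi, TMEDA, −20 to 0 °C; 7, −78 to 0 °C; aq NH4Cl
Reagents that add atoms: none
Why: Addition of lithium 4-methylpiperazin-1-ide masks the aldehyde in the flask as α-amino alkoxide 8, directed ortho-metalation then occurs at either of the two equivalent ring CH positions flanked by OMOM and OMe to give 9, and acylation by 7 should stop at the ketone because the N-methoxy-N-methyl adduct stays chelated until work-up (Weinreb ketone synthesis), which also releases the aldehyde; no stereocentre is formed or touched.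

Step 6
Reactants: 10 3-[(3S)-3-{[tert-butyl(dimethyl)silyl]oxy}-3-phenylpropanoyl]-4-methoxy-2,6-bis(methoxymethoxy)benzaldehyde
Product: 11 2,6-dihydroxy-3-[(3S)-3-hydroxy-3-phenylpropanoyl]-4-methoxybenzaldehyde
Conditions: HCl, MeOH, rt; aqueous work-up
Reagents that add atoms: none
Why: Acid-catalysed methanolysis (transacetalisation) should remove both aryl MOM ethers, each activated by an ortho carbonyl group, and the silyl ether in one operation, while the unactivated benzylic carbinol should neither ionise nor dehydrate at room temperature and the aldehyde is recovered on aqueous work-up.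

Step 7
Reactants: 11 2,6-dihydroxy-3-[(3S)-3-hydroxy-3-phenylpropanoyl]-4-methoxybenzaldehyde; 12 2-methylprop-1-enylboronic acid
Product: 15 (3S)-3-hydroxy-1-(5-hydroxy-7-methoxy-2,2-dimethyl-2H-chromen-6-yl)-3-phenylpropan-1-one, via aminophenol 13 (not isolated), via ortho-quinone methide 14 (not isolated)
Conditions: Bn2NH (30 mol %), 12 (1.5 equiv), dioxane, 80 °C
Reagents that add atoms: none
Why: Dibenzylamine condenses with the formyl group of 11 to an iminium phenoxide, a flanking phenoxide oxygen binds 12 as a tetracoordinate boronate that hands its alkenyl carbon to the iminium carbon (C4–C3 bond, aminophenol 13), and thermal loss of the amine gives the 1-oxatriene 14, which closes the O1–C2 bond and returns the catalyst. The closest known reaction type is the amine-catalysed Petasis borono-Mannich condensation of salicylaldehydes with alkenylboronic acids to 2H-chromenes, and 14 is the same kind of intermediate as in the classical annulation of phenols with 3-methylbut-2-enal. The pyran ring closes by a thermal disrotatory oxa-6π electrocyclisation of 14, driven by the return of benzene aromaticity. No stereocentre is created, since C2 carries two methyl groups and the aminated carbon of 13 becomes C4 of the alkene, and the (S) carbinol lies outside the reacting system. The step needs closure onto the oxygen para to the ketone and not onto the one ortho to it; the ortho hydroxyl is held in the six-membered hydrogen-bonded chelate with the ketone carbonyl, so only the para oxygen should become the carbonyl of 14 and the product keeps the chelate, as is the rule in chromene annulations of 2,4-dihydroxyaryl ketones. Ipso transfer from boron places the CMe2 terminus on oxygen, and the chelated, doubly ortho-substituted ketone should not condense with the secondary amine.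

**Compound list**
1 | 5-methoxyresorcinol (5-methoxybenzene-1,3-diol) | COc1cc(O)cc(O)c1 | starting material
2 | 1-methoxy-3,5-bis(methoxymethoxy)benzene | COCOc1cc(OC)cc(OCOC)c1 | intermediate
3 | [4-methoxy-2,6-bis(methoxymethoxy)phenyl]lithium | [Li]c1c(OCOC)cc(OC)cc1OCOC | intermediate
4 | 4-methoxy-2,6-bis(methoxymethoxy)benzaldehyde | O=Cc1c(OCOC)cc(OC)cc1OCOC | intermediate
5 | ethyl (S)-3-hydroxy-3-phenylpropanoate | CCOC(=O)C[C@H](O)c1ccccc1 | starting material
6 | ethyl (S)-3-{[tert-butyl(dimethyl)silyl]oxy}-3-phenylpropanoate | CCOC(=O)C[C@H](O[Si](C)(C)C(C)(C)C)c1ccccc1 | intermediate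
7 | (S)-3-{[tert-butyl(dimethyl)silyl]oxy}-N-methoxy-N-methyl-3-phenylpropanamide | CON(C)C(=O)C[C@H](O[Si](C)(C)C(C)(C)C)c1ccccc1 | intermediate
8 | lithium [4-methoxy-2,6-bis(methoxymethoxy)phenyl](4-methylpiperazin-1-yl)methanolate | [Li+].[O-]C(N1CCN(C)CC1)c1c(OCOC)cc(OC)cc1OCOC | intermediate
9 | lithium [3-lithio-4-methoxy-2,6-bis(methoxymethoxy)phenyl](4-methylpiperazin-1-yl)methanolate | [Li+].[O-]C(N1CCN(C)CC1)c1c(OCOC)cc(OC)c([Li])c1OCOC | intermediate
10 | 3-[(3S)-3-{[tert-butyl(dimethyl)silyl]oxy}-3-phenylpropanoyl]-4-methoxy-2,6-bis(methoxymethoxy)benzaldehyde | COCOc1cc(OC)c(C(=O)C[C@H](O[Si](C)(C)C(C)(C)C)c2ccccc2)c(OCOC)c1C=O | intermediate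
11 | 2,6-dihydroxy-3-[(3S)-3-hydroxy-3-phenylpropanoyl]-4-methoxybenzaldehyde | COc1cc(O)c(C=O)c(O)c1C(=O)C[C@H](O)c1ccccc1 | intermediate
12 | 2-methylprop-1-enylboronic acid | CC(C)=CB(O)O | starting material
13 | (3S)-1-{3-[1-(dibenzylamino)-3-methylbut-2-en-1-yl]-2,4-dihydroxy-6-methoxyphenyl}-3-hydroxy-3-phenylpropan-1-one (both epimers at the aminated carbon) | COc1cc(O)c(C(C=C(C)C)N(Cc2ccccc2)Cc2ccccc2)c(O)c1C(=O)C[C@H](O)c1ccccc1 | intermediate
14 | (3S)-3-hydroxy-1-[2-hydroxy-6-methoxy-3-(3-methylbut-2-en-1-ylidene)-4-oxocyclohexa-1,5-dien-1-yl]-3-phenylpropan-1-one | COC1=CC(=O)C(=CC=C(C)C)C(O)=C1C(=O)C[C@H](O)c1ccccc1 | intermediate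
15 | (3S)-3-hydroxy-1-(5-hydroxy-7-methoxy-2,2-dimethyl-2H-chromen-6-yl)-3-phenylpropan-1-one | COc1cc2c(c(O)c1C(=O)C[C@H](O)c1ccccc1)C=CC(C)(C)O2 | target

Total step count: 7. Longest linear sequence: 5 (steps 1, 2, 5, 6, 7).

**Steps most likely to fail**

Step 7. The alkenyl transfer from boron may be slow, because the iminium of a 2,6-dihydroxy-4-methoxybenzaldehyde is strongly stabilised. The amine may also induce loss of water from the aldol unit at 80 °C (chalcone, then flavanone), or closure may occur onto the chelated oxygen. The fallback sets out from 10 and comes back to the route at 14 and hence 15. 2-Methylprop-1-enylmagnesium bromide in THF at −78 °C should add to the aldehyde of 10 faster than to the enolisable ketone with its two ortho substituents. This should give (3S)-3-{[tert-butyl(dimethyl)silyl]oxy}-1-[3-(1-hydroxy-3-methylbut-2-en-1-yl)-6-methoxy-2,4-bis(methoxymethoxy)phenyl]-3-phenylpropan-1-one F1 as a mixture of carbinol epimers. HCl in MeOH at rt should then remove the MOM and TBS groups and ionise the allylic, doubly ortho-oxygenated benzylic carbinol with loss of water to the same ortho-quinone methide 14, which closes to 15 without amine or heating.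

Step 5. Ring deprotonation of the alkoxide-bearing arene may be incomplete, leaving butyllithium to consume the amide, or the amine adduct of the hindered aldehyde may revert. The fallback sets out from 4 and comes back at 9. NBS in MeCN at 0 °C should brominate one of the two equivalent open ring positions of 4 to give 3-bromo-4-methoxy-2,6-bis(methoxymethoxy)benzaldehyde F2. Lithium 4-methylpiperazin-1-ide in THF at −20 °C should convert it into lithium [3-bromo-4-methoxy-2,6-bis(methoxymethoxy)phenyl](4-methylpiperazin-1-yl)methanolate F3. Bromine–lithium exchange with one equivalent of n-BuLi at −78 °C, which is fast and stoichiometric, should then give aryllithium 9 for acylation by 7 as before.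

Step 6. Protic acid may dehydrate the freed β-hydroxy ketone, with oxa-Michael closure of the resulting chalcone, or cause solvolysis at the benzylic carbinol. The fallback sets out from 10 and comes back at 11. It unmasks the phenols while the carbinol is still silylated and frees the carbinol afterwards without protic mineral acid. TMSBr in CH2Cl2 at −30 °C, followed by aqueous NaHCO3, should cleave only the two aryl MOM ethers and give 3-[(3S)-3-{[tert-butyl(dimethyl)silyl]oxy}-3-phenylpropanoyl]-2,6-dihydroxy-4-methoxybenzaldehyde F4. HF·pyridine buffered with pyridine in THF at 0 °C should then remove the silyl group to give 11.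

**Further compounds**
F1 | step 7 | (3S)-3-{[tert-butyl(dimethyl)silyl]oxy}-1-[3-(1-hydroxy-3-methylbut-2-en-1-yl)-6-methoxy-2,4-bis(methoxymethoxy)phenyl]-3-phenylpropan-1-one | COCOc1cc(OC)c(C(=O)C[C@H](O[Si](C)(C)C(C)(C)C)c2ccccc2)c(OCOC)c1C(O)C=C(C)C
F2 | step 5 | 3-bromo-4-methoxy-2,6-bis(methoxymethoxy)benzaldehyde | COCOc1cc(OC)c(Br)c(OCOC)c1C=O
F3 | step 5 | lithium [3-bromo-4-methoxy-2,6-bis(methoxymethoxy)phenyl](4-methylpiperazin-1-yl)methanolate | [Li+].[O-]C(N1CCN(C)CC1)c1c(OCOC)cc(OC)c(Br)c1OCOC
F4 | step 6 | 3-[(3S)-3-{[tert-butyl(dimethyl)silyl]oxy}-3-phenylpropanoyl]-2,6-dihydroxy-4-methoxybenzaldehyde | COc1cc(O)c(C=O)c(O)c1C(=O)C[C@H](O[Si](C)(C)C(C)(C)C)c1ccccc1
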